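## Retrosynthetic overview

1. Target 29 ⇐ di-tert-butyl ester 28 (acidolysis) ⇐ axial C4 alcohol 22 + (2E,4E,6E)-octa-2,4,6-trienoic acid 26 (Yamaguchi esterification).
2. 22 ⇐ racemic trans-decalin-4-one 20 by an oxazaborolidine-catalysed reduction run as a kinetic resolution (sets C4 and selects the absolute configuration).
3. 20 ⇐ acyclic keto-diene diester 17: its 2-silyloxydiene undergoes an intramolecular Diels–Alder reaction that closes ring A (through the tether) and ring B (through the [4+2]) in one operation and sets C1, C2, C4a and C8a.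
4. 17 ⇐ methyl ketone 10 + tert-butyl glyoxylate 13 (aldol condensation); 10 ⇐ alkylzinc from mesityl oxide and allylsilane (Sakurai, then HBr) + (E)-enol triflate 8 of tert-butyl acetoacetate (Negishi).
5. Ring order: no ring before step 7; rings A and B form together in step 7.

Assumption: ring positions are numbered as in decahydronaphthalene (C1 and C2 carry the carboxyl groups, C4 the oxygen, C5 the gem-dimethyl group, C8a the methyl group); racemic compounds 19 and 20 are drawn as the enantiomer that is carried on; 13 and 26 are made rather than bought.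

## Route

Step 1
Reactants: 1 4-methylpent-3-en-2-one (mesityl oxide); 2 allyltrimethylsilane
Product: 4 4,4-dimethylhept-6-en-2-one, via titanium enolate 3 (not isolated)
Conditions: TiCl4, CH2Cl2, −78 °C; then H2O
Reagents that add atoms: none
Why: Hosomi–Sakurai conjugate allylation, in which the TiCl4-activated enone is attacked at its β-carbon by the allylsilane terminus to build the gem-dimethyl quaternary carbon and a titanium enolate that is protonated on work-up; no stereocentre is formed.

Step 2
Reactants: 4 4,4-dimethylhept-6-en-2-one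
Product: 5 7-bromo-4,4-dimethylheptan-2-one
Conditions: HBr (gas), (PhCO2)2 (2 mol%), pentane, 0 °C
Reagents that add atoms: hydrogen bromide, Br
Why: Peroxide-initiated radical (anti-Markovnikov, Kharasch) addition of HBr puts bromine on the terminal carbon because the bromine atom adds to give the secondary radical; the ketone is inert and no stereocentre is formed.

Step 3
Reactants: 6 tert-butyl 3-oxobutanoate (tert-butyl acetoacetate)
Product: 8 tert-butyl (2E)-3-{[(trifluoromethyl)sulfonyl]oxy}but-2-enoate, via tetramethylammonium enolate 7 (not isolated)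
Conditions: Tf2O, aq. Me4NOH, hexanes, 5 °C
Reagents that add atoms: trifluoromethanesulfonic anhydride, O=S(=O)(OS(=O)(=O)C(F)(F)F)C(F)(F)F
Why: O-triflation of the acetoacetate enolate under Schotten–Baumann conditions, where the non-chelating ammonium counter-ion lets the enolate adopt the extended shape with oxygen anti to the ester, so the (E)-enol triflate (methyl cis to the ester) results.

Step 4
Reactants: 5 7-bromo-4,4-dimethylheptan-2-one; 8 tert-butyl (2E)-3-{[(trifluoromethyl)sulfonyl]oxy}but-2-enoate
Product: 10 tert-butyl (2E)-3,7,7-trimethyl-9-oxodec-2-enoate, via alkylzinc bromide 9 (not isolated)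
Conditions: Zn dust, LiCl, THF, 40 °C; then 8, Pd(PPh3)4 (5 mol%), THF, 50 °C
Reagents that add atoms: none
Why: LiCl-assisted zinc insertion gives a ketone-tolerant alkylzinc bromide that undergoes Negishi cross-coupling with the enol triflate with retention of alkene geometry, fixing the (E)-trisubstituted enoate (chain trans to the ester) that later dictates the cis relationship of the C8a methyl group and the C1 ester.

Step 5
Reactants: 11 tert-butyl prop-2-enoate (tert-butyl acrylate)
Product: 13 tert-butyl 2-oxoacetate (tert-butyl glyoxylate), via ozonide 12 (not isolated)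
Conditions: O3, CH2Cl2, −78 °C; then Me2S, −78 → 23 °C; distillation
Reagents that add atoms: ozone, [O-][O+]=O
Why: Ozonolysis of the acrylate double bond with reductive work-up gives the glyoxylate and volatile formaldehyde; no stereocentre is formed.

Step 6
Reactants: 10 tert-butyl (2E)-3,7,7-trimethyl-9-oxodec-2-enoate; 13 tert-butyl 2-oxoacetate
Product: 17 di-tert-butyl (2E,10E)-3,7,7-trimethyl-9-oxododeca-2,10-dienedioate, via lithium enolate 14 (not isolated), via lithium aldolate 15 (not isolated), via aldol mesylate 16 (not isolated)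
Conditions: LiN(iPr)2, THF, −78 °C; 13; then MsCl, Et3N, −78 → 23 °C
Reagents that add atoms: none
Why: Aldol condensation, in which kinetic deprotonation occurs at the methyl group (the other α-position is a neopentyl CH2), the enolate adds to the highly electrophilic glyoxylate aldehyde, and mesylation with E1cB elimination gives the thermodynamically favoured (E)-enone.

Step 7
Reactants: 17 di-tert-butyl (2E,10E)-3,7,7-trimethyl-9-oxododeca-2,10-dienedioate
Product: 20 di-tert-butyl (1S,2S,4aS,8aS)-5,5,8a-trimethyl-4-oxodecahydronaphthalene-1,2-dicarboxylate (racemic), via silyl dienol ether 18 (not isolated), via bicyclic silyl enol ether 19 (not isolated)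
Conditions: t-BuMe2SiOTf, Et3N, PhMe, 0 °C, decant; PhMe (0.01 M), 2,6-di-tert-butyl-4-methylphenol, 160 °C (sealed tube); then 1 M HCl, THF, 0 °C
Reagents that add atoms: none
Why: Soft enolisation can occur only at the CH2 next to the quaternary carbon and gives the (Z)-2-silyloxydiene, whose thermal intramolecular Diels–Alder reaction with the (E)-enoate closes rings A and B at once: suprafacial addition of the (E)-dienophile sets the C8a methyl group and the C1 ester cis, the (E)-diene terminus combined with the ester-endo transition state (chair-like tether, the small methyl group taking the axial site beside the gem-dimethyl group) sets the trans ring fusion at C4a and the axial C2 ester cis to the C1 ester, and mild acid hydrolysis of the silyl enol ether unveils the C4 ketone.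

Step 8
Reactants: 20 di-tert-butyl (1S,2S,4aS,8aS)-5,5,8a-trimethyl-4-oxodecahydronaphthalene-1,2-dicarboxylate (racemic)
Product: 22 di-tert-butyl (1S,2S,4R,4aS,8aS)-4-hydroxy-5,5,8a-trimethyldecahydronaphthalene-1,2-dicarboxylate, via borate ester 21 (not isolated)
Conditions: (S)-1-methyl-3,3-diphenyltetrahydro-1H,3H-pyrrolo[1,2-c][1,3,2]oxazaborole (0.3 equiv), catecholborane (0.55 equiv), PhMe, −40 °C, to ca. 50% conversion; aq. pH 9 work-up
Reagents that add atoms: none
Why: Corey–Bakshi–Shibata reduction used as a kinetic resolution: hydride can reach the ketone only from the face opposite the two axial methyl groups and the axial C2 ester, giving the axial (4R) alcohol, and with the (S)-catalyst this substrate-preferred face is also the catalyst-preferred face only in the (1S,2S,4aS,8aS) enantiomer, so that enantiomer is reduced while the mirror-image ketone stays behind and is removed by chromatography (at most 50% yield); the bulky tert-butyl ester at C2 does not lactonise onto the new hydroxyl group.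

Step 9
Reactants: 23 (2E,4E)-hexa-2,4-dienal; 24 propanedioic acid (malonic acid)
Product: 26 (2E,4E,6E)-octa-2,4,6-trienoic acid, via dienylidenemalonic acid 25 (not isolated)
Conditions: pyridine, piperidine (10 mol%), 90 °C; aq. HCl
Reagents that add atoms: none
Why: Knoevenagel–Doebner condensation, in which the alkylidene malonic acid loses CO2 in hot pyridine to give the thermodynamically favoured (2E) acid while the two existing (E) double bonds are untouched.

Step 10
Reactants: 26 (2E,4E,6E)-octa-2,4,6-trienoic acid; 22 di-tert-butyl (1S,2S,4R,4aS,8aS)-4-hydroxy-5,5,8a-trimethyldecahydronaphthalene-1,2-dicarboxylate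
Product: 28 di-tert-butyl (1S,2S,4R,4aS,8aS)-5,5,8a-trimethyl-4-{[(2E,4E,6E)-octa-2,4,6-trienoyl]oxy}decahydronaphthalene-1,2-dicarboxylate, via mixed anhydride 27 (not isolated)
Conditions: 2,4,6-Cl3C6H2COCl, Et3N, THF, 23 °C; then 22, 4-(dimethylamino)pyridine, PhMe, 40 °C
Reagents that add atoms: none
Why: Yamaguchi esterification, in which 4-(dimethylamino)pyridine attacks the mixed anhydride at the less hindered trienoyl carbonyl and the acylpyridinium acylates the hindered axial alcohol with retention at C4, the tert-butyl esters being inert to the base.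

Step 11
Reactants: 28 di-tert-butyl (1S,2S,4R,4aS,8aS)-5,5,8a-trimethyl-4-{[(2E,4E,6E)-octa-2,4,6-trienoyl]oxy}decahydronaphthalene-1,2-dicarboxylate
Product: 29 (1S,2S,4R,4aS,8aS)-5,5,8a-trimethyl-4-{[(2E,4E,6E)-octa-2,4,6-trienoyl]oxy}decahydronaphthalene-1,2-dicarboxylic acid (CNP0462207.1)
Conditions: CF3CO2H–CH2Cl2 (1:3), 0 → 23 °C
Reagents that add atoms: none
Why: Acidolysis of both tert-butyl esters (E1 loss of isobutene) frees the two carboxylic acids and leaves the electron-poor trienoate ester and all five stereocentres untouched.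

## Compound list

1 | 4-methylpent-3-en-2-one (mesityl oxide) | CC(=O)C=C(C)C | starting material
2 | allyltrimethylsilane | C=CC[Si](C)(C)C | starting material
3 | trichlorotitanium (Z)-enolate of 4 (formed in situ) | C/C(O[Ti](Cl)(Cl)Cl)=C/C(C)(C)CC=C | intermediate
4 | 4,4-dimethylhept-6-en-2-one | CC(=O)CC(C)(C)CC=C | intermediate
5 | 7-bromo-4,4-dimethylheptan-2-one | CC(=O)CC(C)(C)CCCBr | intermediate
6 | tert-butyl 3-oxobutanoate | CC(=O)CC(=O)OC(C)(C)C | starting material
7 | tetramethylammonium (E)-enolate of 6, oxygen anti to the ester (formed in situ) | C/C([O-])=C\C(=O)OC(C)(C)C.C[N+](C)(C)C | intermediate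
8 | tert-butyl (2E)-3-{[(trifluoromethyl)sulfonyl]oxy}but-2-enoate | C/C(OS(=O)(=O)C(F)(F)F)=C\C(=O)OC(C)(C)C | intermediate
9 | bromo(4,4-dimethyl-6-oxoheptyl)zinc (formed in situ) | CC(=O)CC(C)(C)CCC[Zn]Br | intermediate
10 | tert-butyl (2E)-3,7,7-trimethyl-9-oxodec-2-enoate | CC(=O)CC(C)(C)CCC/C(C)=C/C(=O)OC(C)(C)C | intermediate
11 | tert-butyl prop-2-enoate | C=CC(=O)OC(C)(C)C | starting material
12 | tert-butyl 1,2,4-trioxolane-3-carboxylate, racemic (formed in situ) | CC(C)(C)OC(=O)C1OCOO1 | intermediate
13 | tert-butyl 2-oxoacetate | O=CC(=O)OC(C)(C)C | intermediate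
14 | tert-butyl (2E)-9-(lithiooxy)-3,7,7-trimethyldeca-2,9-dienoate (formed in situ) | [Li]OC(=C)CC(C)(C)CCC/C(C)=C/C(=O)OC(C)(C)C | intermediate
15 | lithium alkoxide of di-tert-butyl (2E)-11-hydroxy-3,7,7-trimethyl-9-oxododec-2-enedioate, racemic at C11 (formed in situ) | [Li]OC(CC(=O)CC(C)(C)CCC/C(C)=C/C(=O)OC(C)(C)C)C(=O)OC(C)(C)C | intermediate
16 | di-tert-butyl (2E)-3,7,7-trimethyl-11-[(methylsulfonyl)oxy]-9-oxododec-2-enedioate, racemic at C11 (formed in situ) | CS(=O)(=O)OC(CC(=O)CC(C)(C)CCC/C(C)=C/C(=O)OC(C)(C)C)C(=O)OC(C)(C)C | intermediate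
17 | di-tert-butyl (2E,10E)-3,7,7-trimethyl-9-oxododeca-2,10-dienedioate | CC(C)(C)OC(=O)/C=C/C(=O)CC(C)(C)CCC/C(C)=C/C(=O)OC(C)(C)C | intermediate
18 | di-tert-butyl (2E,4Z,10E)-4-[(tert-butyldimethylsilyl)oxy]-6,6,10-trimethyldodeca-2,4,10-trienedioate (formed in situ) | CC(C)(C)OC(=O)/C=C/C(O[Si](C)(C)C(C)(C)C)=C/C(C)(C)CCC/C(C)=C/C(=O)OC(C)(C)C | intermediate
19 | di-tert-butyl (1S,2S,4aS,8aS)-4-[(tert-butyldimethylsilyl)oxy]-5,5,8a-trimethyl-1,2,4a,5,6,7,8,8a-octahydronaphthalene-1,2-dicarboxylate, racemic (formed in situ) | CC(C)(C)[Si](C)(C)OC1=C[C@H](C(=O)OC(C)(C)C)[C@H](C(=O)OC(C)(C)C)[C@@]2(C)CCCC(C)(C)[C@H]12 | intermediate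
20 | di-tert-butyl (1S,2S,4aS,8aS)-5,5,8a-trimethyl-4-oxodecahydronaphthalene-1,2-dicarboxylate, racemic, trans-fused, both esters cis to the C8a methyl group | O=C1C[C@H](C(=O)OC(C)(C)C)[C@H](C(=O)OC(C)(C)C)[C@@]2(C)CCCC(C)(C)[C@H]12 | intermediate
21 | 1,3,2-benzodioxaborol-2-yl ether (borate ester) of 22 (formed in situ) | O(B1Oc2ccccc2O1)[C@@H]1C[C@H](C(=O)OC(C)(C)C)[C@H](C(=O)OC(C)(C)C)[C@@]2(C)CCCC(C)(C)[C@H]12 | intermediate
22 | di-tert-butyl (1S,2S,4R,4aS,8aS)-4-hydroxy-5,5,8a-trimethyldecahydronaphthalene-1,2-dicarboxylate | O[C@@H]1C[C@H](C(=O)OC(C)(C)C)[C@H](C(=O)OC(C)(C)C)[C@@]2(C)CCCC(C)(C)[C@H]12 | intermediate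
23 | (2E,4E)-hexa-2,4-dienal | C/C=C/C=C/C=O | starting material
24 | propanedioic acid | OC(=O)CC(=O)O | starting material
25 | [(2E,4E)-hexa-2,4-dien-1-ylidene]propanedioic acid (formed in situ) | C/C=C/C=C/C=C(C(=O)O)C(=O)O | intermediate
26 | (2E,4E,6E)-octa-2,4,6-trienoic acid | C/C=C/C=C/C=C/C(=O)O | intermediate
27 | (2E,4E,6E)-octa-2,4,6-trienoic 2,4,6-trichlorobenzoic anhydride (formed in situ) | C/C=C/C=C/C=C/C(=O)OC(=O)c1c(Cl)cc(Cl)cc1Cl | intermediate
28 | di-tert-butyl (1S,2S,4R,4aS,8aS)-5,5,8a-trimethyl-4-{[(2E,4E,6E)-octa-2,4,6-trienoyl]oxy}decahydronaphthalene-1,2-dicarboxylate | C/C=C/C=C/C=C/C(=O)O[C@@H]1C[C@H](C(=O)OC(C)(C)C)[C@H](C(=O)OC(C)(C)C)[C@@]2(C)CCCC(C)(C)[C@H]12 | intermediate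
29 | (1S,2S,4R,4aS,8aS)-5,5,8a-trimethyl-4-{[(2E,4E,6E)-octa-2,4,6-trienoyl]oxy}decahydronaphthalene-1,2-dicarboxylic acid | C/C=C/C=C/C=C/C(=O)O[C@@H]1C[C@H](C(=O)O)[C@H](C(=O)O)[C@@]2(C)CCCC(C)(C)[C@H]12 | target

## Step count and risks

Total step count: 11. Longest linear sequence: 8 steps (1, 2, 4, 6, 7, 8, 10, 11).

**Step 7** is the most likely to fail. The cycloaddition joins a fully substituted dienophile carbon to a diene terminus beside a quaternary carbon, so it may need temperatures at which tert-butyl esters start to lose isobutene. The trans/cis ring-fusion ratio of a thermal intramolecular Diels–Alder reaction of this type may be modest, and the cis-fused adduct carries the wrong C2 configuration. The fallback replaces the pericyclic step by an ionic cascade below room temperature. It sets out from 17, which is added slowly to LiN(SiMe3)2 in hexane–Et2O at −78 °C to give the lithium dienolate F1. On warming, a lithium bridge between the enolate oxygen and the enoate carbonyl organises a Michael addition that closes ring A and gives the ring-A-closed lithium ester enolate F2. F2 closes ring B by a second Michael addition onto the enone to give the bicyclic lithium enolate F3. Quenching with aqueous NH4Cl returns to the route at 20.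

**Step 8** is the second risk. The ketone is very hindered, so the catalysed reduction may be slow relative to uncatalysed reduction, and the selectivity factor of the resolution may be too low for a single enantiomer. The fallback separates resolution from reduction. It sets out from 20, whose enantiomers are separated by preparative chromatography on a chiral stationary phase (amylose tris(3,5-dimethylphenylcarbamate), supercritical CO2–iPrOH) to give the single-enantiomer ketone F4. F4 is reduced with NaBH4 in MeOH at 0 °C under substrate control alone (hydride from the open face), which returns to the route at 22.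

**Step 10** is the third risk. The hydroxyl group is syn-axial to two methyl groups and an ester, so acylation by the bulky conjugated acyl donor may stall, and base can deconjugate the trienoyl unit through a vinylketene. The fallback builds the side chain on the oxygen instead of delivering it whole. It sets out from 22, which is esterified with diethylphosphonoacetic acid and N,N'-dicyclohexylcarbodiimide in CH2Cl2 (a small, linear acyl donor that reacts through its ketene) to give the phosphonoacetate F5. Horner–Wadsworth–Emmons olefination of F5 with (2E,4E)-hexa-2,4-dienal 23 (LiCl, 1,8-diazabicyclo[5.4.0]undec-7-ene, MeCN, 23 °C) forms the (2E) double bond and returns to the route at 28.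

## Further compounds

F1 | step 7 | lithium (Z)-dienolate of 17, di-tert-butyl (2E,4Z,10E)-4-(lithiooxy)-6,6,10-trimethyldodeca-2,4,10-trienedioate | CC(C)(C)OC(=O)/C=C/C(O[Li])=C/C(C)(C)CCC/C(C)=C/C(=O)OC(C)(C)C
F2 | step 7 | ring-A-closed lithium ester enolate, tert-butyl (2E)-4-{(1S,2R)-2-[2-tert-butoxy-2-(lithiooxy)ethenyl]-2,6,6-trimethylcyclohexyl}-4-oxobut-2-enoate, racemic | CC(C)(C)OC(=O)/C=C/C(=O)[C@H]1C(C)(C)CCC[C@]1(C)/C=C(\O[Li])OC(C)(C)C
F3 | step 7 | bicyclic lithium enolate, di-tert-butyl (1S,2S,4aS,8aS)-4-(lithiooxy)-5,5,8a-trimethyl-1,2,4a,5,6,7,8,8a-octahydronaphthalene-1,2-dicarboxylate, racemic | [Li]OC1=C[C@H](C(=O)OC(C)(C)C)[C@H](C(=O)OC(C)(C)C)[C@@]2(C)CCCC(C)(C)[C@H]12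
F4 | step 8 | di-tert-butyl (1S,2S,4aS,8aS)-5,5,8a-trimethyl-4-oxodecahydronaphthalene-1,2-dicarboxylate, single enantiomer | O=C1C[C@H](C(=O)OC(C)(C)C)[C@H](C(=O)OC(C)(C)C)[C@@]2(C)CCCC(C)(C)[C@H]12
F5 | step 10 | di-tert-butyl (1S,2S,4R,4aS,8aS)-4-{[(diethoxyphosphoryl)acetyl]oxy}-5,5,8a-trimethyldecahydronaphthalene-1,2-dicarboxylate | CCOP(=O)(OCC)CC(=O)O[C@@H]1C[C@H](C(=O)OC(C)(C)C)[C@H](C(=O)OC(C)(C)C)[C@@]2(C)CCCC(C)(C)[C@H]12
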